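Its constants were drawn at random within sensible limits; the flask was simulated.

**Two exits.** The pitfall is to take a shrinking Q for a finished run: Q leaves by two exits, and one of them ends at J, not at X.

| flask | Q | G | D | E | remark | time |
|---|---|---|---|---|---|---|
| epsilon | 0.080 M | 0.0960 M | 0.0400 M | 1.6 mM | a single well-mixed tank run continuously and read at steady state, 5.00 min in it on average |  |
| delta | 0.080 M | 0.0960 M | 0.0400 M | 1.6 mM | a single well-mixed tank run continuously and read at steady state, 1.0 min in it on average |  |
| alpha | 0.080 M | 0.0960 M | 0.0400 M | 1.6 mM | a closed flask charged with all of it at once and left for 1.0 min | 1.0 min |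
| zeta | 0.080 M | 0.0960 M (fed, over 0.800 min) | 0.0400 M | 1.6 mM | all but G at the start; G goes in evenly over 0.800 min, the run ends at 1.0 min | 1.0 min |

    Q + E ⇌ E + J (K1 = 5.77, k1 = 52.4 L mol⁻¹ s⁻¹)
    E + J ⇌ E.J (K2 = 5.2 L mol⁻¹, k2 = 739 L mol⁻¹ s⁻¹)
    G + E.J → E + X (k3 = 34.5 L mol⁻¹ s⁻¹)
    Q + D → Q.D (k4 = 1.14 L mol⁻¹ s⁻¹)

- the set-up with the highest amount of X at the outlet or at the end, in percent of the Q put in ("none" if the first two lie within 2 percentage points) (epsilon / delta / alpha / zeta / none)
- amount of X at the outlet or at the end, in percent of the Q put in, epsilon
- amount of X at the outlet or at the end, in percent of the Q put in, delta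
- amount of X at the outlet or at the end, in percent of the Q put in, alpha
- amount of X at the outlet or at the end, in percent of the Q put in, zeta

**One number.** I compare the exits at the moment of charging, where c(Q) cancels. What remains is the split number S, the rate constant of Q + E times c(E) over that of Q + D times c(D), a selectivity factor: 1.84. Taken as it stands, it sends 35.2% of Q to Q.D and leaves a ceiling of 64.8% for X. S contains neither G nor time, so the four set-ups share it.

**Its drift.** S rises as D is used, reaching 3.68 at half of c(D), which lowers the loss. But the first step runs back, with equilibrium constant 5.77, so J returns some Q to D, which raises the loss. I therefore keep 64.8% as an approximate ceiling.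

**Its limit.** S cannot rank the set-ups, so I need a clock. E.J falls back at 142 s⁻¹, faster than it goes on with G at 3.31 s⁻¹, so E.J stays close to balance with E and J. J then lives about 0.605 min with G as charged. Epsilon's average stay of 5.00 min is longer than that life, by a factor of 8.26, while the other set-ups have 1.0 min, a factor of 1.65, so I choose epsilon, with X near 57.8% of Q, and less as G is used.

**The result.** The forecast names epsilon, with 54% for epsilon, 30.5% for delta, 39.5% for alpha and 30% for zeta, since “X formation is the slow step and needs time”. The simulation gives epsilon as best, with 53.7%, 30.1%, 38.7% and 29.4% in that order.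

**S again.** In zeta at 1.00 min, the forward Q + E rate stands at 5.0 times the Q + D rate, above the starting S, with 32% of D left and Q.D at 33.8%. Left until 10.0 min, zeta holds X at 61.6% and Q.D at 38.4%, beside 64.8% and 35.2%. A neighbour of zeta with 0.068 M of D has S of 1.08, hence a share of 48.1%, and at 1.00 min it shows Q.D at 49.6% and X at 24.6%.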